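Readings and results were computed for substances that don't exist; the scatter is artificial.

I began with the north run, the nearest to this flask: the same E, but 40 mM of J against 60.0 mM.

| setting | north | south-east | flask |
|---|---|---|---|
| E | 20 mM | 20 mM | 20 mM |
| J | 40 mM | 90 mM | 60.0 mM |
| remark | run made earlier | run made earlier |  |
| time |  |  | 12 h |

| run | time / h | D / % | X / % | E / % |
|---|---|---|---|---|
| north | 1.00 | 77.2 | 2.9 | 0 |
| north | 2.00 | 66.3 | 5.6 | 0 |
| north | 2.50 | 63.9 | 7.3 | 1.0 |
| north | 4.00 | 55.9 | 11.0 | 1.6 |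
| north | 6.00 | 48.1 | 18.2 | 0 |
| north | 10.0 | 43.4 | 25.8 | 1.5 |
| north | 15.0 | 36.5 | 34.4 | 0 |
| south-east | 2.00 | 21.6 | 3.8 | 1.6 |
| south-east | 4.00 | 6.2 | 7.9 | 0 |
| south-east | 6.00 | 1.3 | 6.9 | 1.8 |
| south-east | 8.00 | 0 | 8.7 | 0.1 |
| south-east | 10.0 | 0.4 | 8.5 | 0 |
| south-east | 12.0 | 0 | 7.9 | 1.2 |
| south-east | 15.0 | 0 | 10.0 | 1.0 |

(each reading ± 1 percentage point)

- equivalents of J to E, everything else as given, that leave most D at 12 h
- the amount of D then, in percent of the E charged
- the amount of D with the amounts as given



E stood within the scatter of zero at the first readings, and I took one J per E for that step, so what counted was the spare J, cJ minus cE. D fell at 0.0307 h⁻¹ late in the north run but at 0.624 h⁻¹ early in the south-east run, far faster. I read this as a pseudo-first-order loss at rate k·cJ, with cJ shrinking as D is lost. One k fitted both stretches with a price of 1.55, the mM of J spent per mM of D lost, and k = 0.0144 mM⁻¹ h⁻¹.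

The north spare buys 12.9 mM of D loss, less than the 20 mM of D made, so I reckoned that D levels off near 35.5%. This flask's spare of 40.0 mM buys 25.8 mM, more than its D, so I reckoned no such floor for D. On my first round I held J at the spare, which gave D a half-life of 1.20 h, short against 12 h. So in my reckoning J falls towards a = 9.03 mM as D goes. On the second round I put that fall back in: cD/(a + ν·cD) drops from cE/s by the factor exp(−k·a·t), which left D at 5.66%. At one J per E the spare is zero, so I put the most D there.

The forecast, which differs from mine, gave 24%, and 57% at 1.2 equiv, “where little J is left to overreact”.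

The flask gave 8.38%, and the most D, 92.0%, came at 1.04 equiv.

    E + J → D + Z (k = 16.0 L mol⁻¹ min⁻¹)
    J + X ⇌ Q + Z (K = 27.0, k = 38.0 L mol⁻¹ min⁻¹)
    J + D → X + Z (k = 0.340 L mol⁻¹ min⁻¹)
    J ⇌ G (K = 0.320, k = 0.00940 min⁻¹)

In this flask D stood above my figure, and at 120 h, with D at 0%, J and G together held 6.06 mM against my 9.03 mM. With 34 mM of E and the same J, the spare is 26.0 mM, which at my price buys 16.8 mM of D loss, less than that E. So D reckons out at 50.6% of its E. That flask held D at 44.9% at 12.0 h.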